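**Plan**
- Retrosynthesis: the dihydropyran ring is cut last, across C4–C3 and O1–C2, into an o-quinone methide of ring A and styrene. The C4 carbon is then removed from a C2-symmetric 2-(benzofuran-2-yl)-5-methoxyresorcinol, and the furan ring is cut (C3a–C3 and O1–C2 of the benzofuran) into an o-iodophenol and an arylacetylene.
- Forward: the iodophenol comes from 3-methoxy-2-methylphenol (C–H borylation/oxidation, ortho-iodination) and the alkyne from 5-methoxyresorcinol (directed metalation/formylation, homologation). The furan ring is closed by Sonogashira coupling/5-endo cyclisation, the resorcinol ring is formylated and the aldehyde reduced, and the pyran ring is closed last.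
- Enabling feature: ring A is a phloroglucinol ring in which C4a lies between the C8a–OH and the C5–OMe, with O7 para. Only one o-quinone methide (O1=C8a–C4a=C4) can form, it is stabilised by the 5- and 7-oxygens, and the polarity of styrene places the phenyl-bearing carbon on O1.
- Stereochemistry: the only stereocentre, C2 (S), is set in the ring-forming cycloaddition by a chiral Brønsted acid; the one later step (desilylation) does not touch it.

Key step: step 12

Assumption: the sense of induction of the chiral acid in step 12 cannot be predicted with confidence. The catalyst enantiomer that gives the (2S)-product is to be fixed by a screen and checked against 20 of defined configuration from the CBS/Mitsunobu fallback.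
Abbreviations: TIPS = triisopropylsilyl; MOM = methoxymethyl; Bf = 4-methoxy-5-methyl-6-[(triisopropylsilyl)oxy]-1-benzofuran-2-yl.

**Step 1**
Reactants: 1 3-methoxy-2-methylphenol
Product: 2 triisopropyl(3-methoxy-2-methylphenoxy)silane
Conditions: TIPSCl, imidazole, DMF, rt
Reagents that add atoms: triisopropylsilyl chloride, CC(C)[Si](Cl)(C(C)C)C(C)C
Why: Standard silylation of a phenol; the bulky TIPS ether should survive organometallic, basic and mildly acidic steps and later serves as a steric shield.

**Step 2**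
Reactants: 2 triisopropyl(3-methoxy-2-methylphenoxy)silane
Product: 4 3-methoxy-4-methyl-5-[(triisopropylsilyl)oxy]phenol, via aryl pinacol boronate 3 (not isolated)
Conditions: [Ir(OMe)(cod)]2 (cat.), dtbpy (cat.), B2pin2 (1 equiv), THF, 80 °C; then Oxone, acetone/H2O, rt
Reagents that add atoms: bis(pinacolato)diboron, CC1(C)OB(OC1(C)C)B1OC(C)(C)C(C)(C)O1 (boron of intermediate 3 only); potassium peroxymonosulfate (Oxone), [K+].[O-]S(=O)(=O)OO (the phenol oxygen)
Why: Sterically governed Ir-catalysed aromatic C–H borylation should hit the only C–H not ortho to a substituent (meta to both OMe and OTIPS), and one-pot C–B oxidation should give the phenol at that position.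

**Step 3**
Reactants: 4 3-methoxy-4-methyl-5-[(triisopropylsilyl)oxy]phenol
Product: 5 2-iodo-3-methoxy-4-methyl-5-[(triisopropylsilyl)oxy]phenol
Conditions: NIS (1.0 equiv), MeCN, −20 → 0 °C
Reagents that add atoms: N-iodosuccinimide, O=C1CCC(=O)N1I
Why: Electrophilic aromatic iodination ortho to the free phenol; the para position carries the methyl group and the ortho site next to OTIPS is shielded by the silyl group, so iodine should enter between OH and OMe.

**Step 4**
Reactants: 6 5-methoxybenzene-1,3-diol
Product: 7 1-methoxy-3,5-bis(methoxymethoxy)benzene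
Conditions: MOMCl, i-Pr2NEt, CH2Cl2, 0 °C → rt
Reagents that add atoms: chloromethyl methyl ether, COCCl
Why: Routine O-alkylation to the bis-MOM ether, which protects both phenols and supplies two cooperative directing groups for the next step.

**Step 5**
Reactants: 7 1-methoxy-3,5-bis(methoxymethoxy)benzene
Product: 9 4-methoxy-2,6-bis(methoxymethoxy)benzaldehyde, via aryllithium 8 (not isolated)
Conditions: n-BuLi, THF, 0 °C; DMF, 0 °C → rt; then H2O
Reagents that add atoms: n-butyllithium, [Li]CCCC (lithium of intermediate 8 only); N,N-dimethylformamide, CN(C)C=O (the formyl group)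
Why: Directed ortho-metalation; the position between the two chelating OMOM groups should be lithiated in preference to those next to the weaker OMe director, and DMF formylates the aryllithium.

**Step 6**
Reactants: 9 4-methoxy-2,6-bis(methoxymethoxy)benzaldehyde
Product: 10 2-ethynyl-5-methoxy-1,3-bis(methoxymethoxy)benzene
Conditions: dimethyl (1-diazo-2-oxopropyl)phosphonate, K2CO3, MeOH, rt
Reagents that add atoms: dimethyl (1-diazo-2-oxopropyl)phosphonate, CC(=O)C(=[N+]=[N-])P(=O)(OC)OC
Why: Seyferth–Gilbert homologation in the Ohira–Bestmann variant converts the aldehyde into the terminal alkyne under mild base that leaves the MOM acetals intact.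

**Step 7**
Reactants: 5 2-iodo-3-methoxy-4-methyl-5-[(triisopropylsilyl)oxy]phenol; 10 2-ethynyl-5-methoxy-1,3-bis(methoxymethoxy)benzene
Product: 12 2-[4-methoxy-2,6-bis(methoxymethoxy)phenyl]-4-methoxy-5-methyl-6-[(triisopropylsilyl)oxy]-1-benzofuran, via alkynylphenol 11 (not isolated)
Conditions: PdCl2(PPh3)2 (cat.), CuI (cat.), Et3N, DMF, 60 → 90 °C
Reagents that add atoms: none
Why: Sonogashira coupling followed by metal-assisted 5-endo-dig hydroalkoxylation (domino benzofuran synthesis from o-iodophenols); only the iodophenol ring carries a free OH, so the furan ring should close on the correct ring.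

**Step 8**
Reactants: 12 2-[4-methoxy-2,6-bis(methoxymethoxy)phenyl]-4-methoxy-5-methyl-6-[(triisopropylsilyl)oxy]-1-benzofuran
Product: 13 5-methoxy-2-Bf-benzene-1,3-diol
Conditions: 3 M HCl (aq), MeOH/THF, 40 °C
Reagents that add atoms: none
Why: Acid-catalysed acetal exchange removes both MOM groups; an aryl TIPS ether should be stable to dilute methanolic acid.

**Step 9**
Reactants: 13 5-methoxy-2-Bf-benzene-1,3-diol
Product: 15 2,4-dihydroxy-6-methoxy-3-Bf-benzaldehyde, via hydroxymethylphenol magnesium salt 14 (not isolated)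
Conditions: MgCl2, Et3N, (CH2O)n, MeCN, reflux; then 1 M HCl
Reagents that add atoms: paraformaldehyde (as formaldehyde), C=O
Why: Magnesium phenoxide-mediated ortho-formylation (Casnati–Skattebøl) occurs only ortho to a free phenolic OH, so only the resorcinol ring should react; its two open ortho sites are equivalent by symmetry and the first formyl group slows a second.

**Step 10**
Reactants: 15 2,4-dihydroxy-6-methoxy-3-Bf-benzaldehyde
Product: 16 2-hydroxy-6-methoxy-3-Bf-4-[(triisopropylsilyl)oxy]benzaldehyde
Conditions: TIPSCl (1.05 equiv), imidazole, DMF, 0 °C → rt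
Reagents that add atoms: triisopropylsilyl chloride, CC(C)[Si](Cl)(C(C)C)C(C)C
Why: Selective silylation of the more acidic, non-chelated OH para to the formyl group; the ortho OH is held in an intramolecular hydrogen bond to the carbonyl and should stay free.

**Step 11**
Reactants: 16 2-hydroxy-6-methoxy-3-Bf-4-[(triisopropylsilyl)oxy]benzaldehyde
Product: 17 2-(hydroxymethyl)-3-methoxy-6-Bf-5-[(triisopropylsilyl)oxy]phenol
Conditions: NaBH4, THF/EtOH, 0 °C
Reagents that add atoms: none
Why: Borohydride reduction of the aryl aldehyde gives the o-hydroxybenzyl alcohol, the quinone methide precursor; it is to be used without storage.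

**Step 12**
Reactants: 17 2-(hydroxymethyl)-3-methoxy-6-Bf-5-[(triisopropylsilyl)oxy]phenol; 18 styrene
Product: 20 (2S)-5-methoxy-8-Bf-2-phenyl-7-[(triisopropylsilyl)oxy]-3,4-dihydro-2H-1-benzopyran, via o-quinone methide 19 (not isolated)
Conditions: 18 (5 equiv), chiral BINOL-derived N-triflylphosphoramide with 3,3'-bis(2,4,6-triisopropylphenyl) groups (10 mol%, enantiomer fixed by screening), 5 Å MS, PhMe, −20 → 0 °C
Reagents that add atoms: none
Why: Proposed new method: the chiral acid ionises the benzylic C–OH of 17 to the o-quinone methide 19, held as a hydrogen-bonded ion pair with the chiral phosphoramide anion; the terminal CH2 of styrene attacks the exocyclic methide carbon (future C4) while the positive charge developing at the PhCH carbon is captured by the quinone methide oxygen in a concerted but strongly asynchronous inverse-electron-demand oxa-[4+2] cycloaddition. The closest known reaction types are the chiral phosphoric acid or N-triflylphosphoramide-catalysed [4+2] cycloadditions of in situ generated aryl-substituted o-quinone methides with styrenes and the chiral-acid-catalysed asymmetric Prins reaction of styrenes with formaldehyde; new here is a methide with an unsubstituted CH2 terminus and a bulky group beside the quinone methide oxygen. The dihydropyran ring closes by intermolecular [4+2] between the four-atom unit O1=C8a–C4a=C4 and the two alkene carbons of styrene, the C4–C3 bond leading and the O1–C2 bond completing the six-membered ring. The single new stereocentre C2 is controlled by the catalyst: the chiral anion bound at O1 should shield one face of the PhCH terminus during C–O bond formation. The step needs regioselectivity for the 2-phenyl isomer (secured by polarity, phenyl stabilising charge on the carbon that bonds to oxygen), a single site of quinone methide formation (secured because C5 carries OMe and O7 is silylated, so only the C8a–OH flanks the benzylic carbon) and chemoselectivity for styrene over self-arylation (secured by the TIPS groups flanking the nucleophilic C6 and benzofuran C7 positions and by excess styrene).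

**Step 13**
Reactants: 20 (2S)-5-methoxy-8-Bf-2-phenyl-7-[(triisopropylsilyl)oxy]-3,4-dihydro-2H-1-benzopyran
Product: 21 (2S)-8-(6-hydroxy-4-methoxy-5-methyl-1-benzofuran-2-yl)-5-methoxy-2-phenyl-3,4-dihydro-2H-1-benzopyran-7-ol
Conditions: TBAF (2.5 equiv), AcOH (2.5 equiv), THF, 0 °C → rt
Reagents that add atoms: none
Why: Fluoride cleavage of both aryl silyl ethers under acetic acid buffering should free the two phenols without ionising the benzylic C2–O bond, so the stereocentre is retained.

**Compound list**
1 | 3-methoxy-2-methylphenol | COc1cccc(O)c1C | starting material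
2 | triisopropyl(3-methoxy-2-methylphenoxy)silane | COc1cccc(O[Si](C(C)C)(C(C)C)C(C)C)c1C | intermediate
3 | 2-{3-methoxy-4-methyl-5-[(triisopropylsilyl)oxy]phenyl}-4,4,5,5-tetramethyl-1,3,2-dioxaborolane (not isolated) | COc1cc(B2OC(C)(C)C(C)(C)O2)cc(O[Si](C(C)C)(C(C)C)C(C)C)c1C | intermediate
4 | 3-methoxy-4-methyl-5-[(triisopropylsilyl)oxy]phenol | COc1cc(O)cc(O[Si](C(C)C)(C(C)C)C(C)C)c1C | intermediate
5 | 2-iodo-3-methoxy-4-methyl-5-[(triisopropylsilyl)oxy]phenol | COc1c(I)c(O)cc(O[Si](C(C)C)(C(C)C)C(C)C)c1C | intermediate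
6 | 5-methoxybenzene-1,3-diol | COc1cc(O)cc(O)c1 | starting material
7 | 1-methoxy-3,5-bis(methoxymethoxy)benzene | COCOc1cc(OC)cc(OCOC)c1 | intermediate
8 | [4-methoxy-2,6-bis(methoxymethoxy)phenyl]lithium (not isolated) | [Li]c1c(OCOC)cc(OC)cc1OCOC | intermediate
9 | 4-methoxy-2,6-bis(methoxymethoxy)benzaldehyde | COCOc1cc(OC)cc(OCOC)c1C=O | intermediate
10 | 2-ethynyl-5-methoxy-1,3-bis(methoxymethoxy)benzene | C#Cc1c(OCOC)cc(OC)cc1OCOC | intermediate
11 | 3-methoxy-2-{[4-methoxy-2,6-bis(methoxymethoxy)phenyl]ethynyl}-4-methyl-5-[(triisopropylsilyl)oxy]phenol (not isolated) | COCOc1cc(OC)cc(OCOC)c1C#Cc1c(O)cc(O[Si](C(C)C)(C(C)C)C(C)C)c(C)c1OC | intermediate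
12 | 2-[4-methoxy-2,6-bis(methoxymethoxy)phenyl]-4-methoxy-5-methyl-6-[(triisopropylsilyl)oxy]-1-benzofuran | COCOc1cc(OC)cc(OCOC)c1-c1cc2c(OC)c(C)c(O[Si](C(C)C)(C(C)C)C(C)C)cc2o1 | intermediate
13 | 5-methoxy-2-{4-methoxy-5-methyl-6-[(triisopropylsilyl)oxy]-1-benzofuran-2-yl}benzene-1,3-diol | COc1cc(O)c(-c2cc3c(OC)c(C)c(O[Si](C(C)C)(C(C)C)C(C)C)cc3o2)c(O)c1 | intermediate
14 | 4-(hydroxymethyl)-5-methoxy-2-{4-methoxy-5-methyl-6-[(triisopropylsilyl)oxy]-1-benzofuran-2-yl}benzene-1,3-diol (present as magnesium salt, neutral form drawn, not isolated) | COc1cc(O)c(-c2cc3c(OC)c(C)c(O[Si](C(C)C)(C(C)C)C(C)C)cc3o2)c(O)c1CO | intermediate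
15 | 2,4-dihydroxy-6-methoxy-3-{4-methoxy-5-methyl-6-[(triisopropylsilyl)oxy]-1-benzofuran-2-yl}benzaldehyde | COc1cc(O)c(-c2cc3c(OC)c(C)c(O[Si](C(C)C)(C(C)C)C(C)C)cc3o2)c(O)c1C=O | intermediate
16 | 2-hydroxy-6-methoxy-3-{4-methoxy-5-methyl-6-[(triisopropylsilyl)oxy]-1-benzofuran-2-yl}-4-[(triisopropylsilyl)oxy]benzaldehyde | COc1cc(O[Si](C(C)C)(C(C)C)C(C)C)c(-c2cc3c(OC)c(C)c(O[Si](C(C)C)(C(C)C)C(C)C)cc3o2)c(O)c1C=O | intermediate
17 | 2-(hydroxymethyl)-3-methoxy-6-{4-methoxy-5-methyl-6-[(triisopropylsilyl)oxy]-1-benzofuran-2-yl}-5-[(triisopropylsilyl)oxy]phenol | COc1cc(O[Si](C(C)C)(C(C)C)C(C)C)c(-c2cc3c(OC)c(C)c(O[Si](C(C)C)(C(C)C)C(C)C)cc3o2)c(O)c1CO | intermediate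
18 | styrene | C=Cc1ccccc1 | starting material
19 | 5-methoxy-6-methylidene-2-{4-methoxy-5-methyl-6-[(triisopropylsilyl)oxy]-1-benzofuran-2-yl}-3-[(triisopropylsilyl)oxy]cyclohexa-2,4-dien-1-one (not isolated) | C=C1C(=O)C(-c2cc3c(OC)c(C)c(O[Si](C(C)C)(C(C)C)C(C)C)cc3o2)=C(O[Si](C(C)C)(C(C)C)C(C)C)C=C1OC | intermediate
20 | (2S)-5-methoxy-8-{4-methoxy-5-methyl-6-[(triisopropylsilyl)oxy]-1-benzofuran-2-yl}-2-phenyl-7-[(triisopropylsilyl)oxy]-3,4-dihydro-2H-1-benzopyran | COc1cc(O[Si](C(C)C)(C(C)C)C(C)C)c(-c2cc3c(OC)c(C)c(O[Si](C(C)C)(C(C)C)C(C)C)cc3o2)c2c1CC[C@@H](c1ccccc1)O2 | intermediate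
21 | (2S)-8-(6-hydroxy-4-methoxy-5-methyl-1-benzofuran-2-yl)-5-methoxy-2-phenyl-3,4-dihydro-2H-1-benzopyran-7-ol | COc1cc(O)c(-c2cc3c(OC)c(C)c(O)cc3o2)c2c1CC[C@@H](c1ccccc1)O2 | target

**Totals**
Total step count: 13. Longest linear sequence: 10 steps (steps 1–3 then 7–13; the branch through steps 4–6 then 7–13 is equally long).

**Steps most likely to fail**

1. Step 12 (Proposed new method). The ion pair may be too loose, or an uncatalysed background cycloaddition may compete, giving poor facial selectivity at C2; the quinone methide may also be consumed by arylation of a second molecule, and styrene may oligomerise. The fallback uses known chemistry, sets out from 16 and returns at 20. Wittig olefination of 16 with (benzoylmethylene)triphenylphosphorane (PhMe, 90 °C) should give (E)-3-{2-hydroxy-6-methoxy-3-Bf-4-[(triisopropylsilyl)oxy]phenyl}-1-phenylprop-2-en-1-one F1. Chemoselective hydrogenation of the alkene (H2, Pd/C poisoned with Ph2S, EtOAc) should give the saturated ketone 3-{2-hydroxy-6-methoxy-3-Bf-4-[(triisopropylsilyl)oxy]phenyl}-1-phenylpropan-1-one F2. Corey–Bakshi–Shibata reduction with the (S)-oxazaborolidine and BH3·SMe2 (THF, −20 °C) should give (1R)-3-{2-hydroxy-6-methoxy-3-Bf-4-[(triisopropylsilyl)oxy]phenyl}-1-phenylpropan-1-ol F3. Intramolecular Mitsunobu etherification (PPh3, DIAD, THF, 0 °C) should then close the pyran ring with inversion to (S)-configured 20.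

2. Step 3. Site selectivity between the two positions ortho to the phenol may be poor, and over-iodination may occur. The fallback sets out from 4 and returns at 5. Protection of 4 (MOMCl, i-Pr2NEt) should give triisopropyl[3-methoxy-5-(methoxymethoxy)-2-methylphenoxy]silane F4. Directed ortho-metalation between the OMOM and OMe groups (n-BuLi, THF, 0 °C; then I2) should give triisopropyl[4-iodo-3-methoxy-5-(methoxymethoxy)-2-methylphenoxy]silane F5. Cleavage of the MOM ether (HCl, MeOH, rt) should give 5.

3. Step 7. Oxidative addition into the di-ortho-substituted, electron-rich aryl iodide may be slow, so that oxidative homocoupling of alkyne 10 dominates, and ring closure of the hindered alkynylphenol may stall. The fallback replaces the alkyne annulation by a biaryl coupling; it sets out from 5 and from 8 (made from 7 as in step 5) and returns at 12.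
   - Sonogashira coupling of 5 with the small alkyne ethynyltrimethylsilane (PdCl2(PPh3)2, CuI, Et3N) should give 3-methoxy-4-methyl-5-[(triisopropylsilyl)oxy]-2-[(trimethylsilyl)ethynyl]phenol F6.
   - Gold-catalysed 5-endo cycloisomerisation (Ph3PAuCl/AgOTf, CH2Cl2) should give 4-methoxy-5-methyl-6-[(triisopropylsilyl)oxy]-2-(trimethylsilyl)-1-benzofuran F7.
   - ipso-Iododesilylation (ICl, CH2Cl2, −78 °C) should give 2-iodo-4-methoxy-5-methyl-6-[(triisopropylsilyl)oxy]-1-benzofuran F8.
   - Transmetalation of 8 with ZnCl2 should give [4-methoxy-2,6-bis(methoxymethoxy)phenyl]zinc chloride F9, and Negishi coupling of F8 with F9 (Pd2(dba)3, SPhos, THF, 50 °C) should give 12.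

**Further compounds**
F1 | step 12 | (E)-3-{2-hydroxy-6-methoxy-3-{4-methoxy-5-methyl-6-[(triisopropylsilyl)oxy]-1-benzofuran-2-yl}-4-[(triisopropylsilyl)oxy]phenyl}-1-phenylprop-2-en-1-one | COc1cc(O[Si](C(C)C)(C(C)C)C(C)C)c(-c2cc3c(OC)c(C)c(O[Si](C(C)C)(C(C)C)C(C)C)cc3o2)c(O)c1/C=C/C(=O)c1ccccc1
F2 | step 12 | 3-{2-hydroxy-6-methoxy-3-{4-methoxy-5-methyl-6-[(triisopropylsilyl)oxy]-1-benzofuran-2-yl}-4-[(triisopropylsilyl)oxy]phenyl}-1-phenylpropan-1-one | COc1cc(O[Si](C(C)C)(C(C)C)C(C)C)c(-c2cc3c(OC)c(C)c(O[Si](C(C)C)(C(C)C)C(C)C)cc3o2)c(O)c1CCC(=O)c1ccccc1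
F3 | step 12 | (1R)-3-{2-hydroxy-6-methoxy-3-{4-methoxy-5-methyl-6-[(triisopropylsilyl)oxy]-1-benzofuran-2-yl}-4-[(triisopropylsilyl)oxy]phenyl}-1-phenylpropan-1-ol | COc1cc(O[Si](C(C)C)(C(C)C)C(C)C)c(-c2cc3c(OC)c(C)c(O[Si](C(C)C)(C(C)C)C(C)C)cc3o2)c(O)c1CC[C@@H](O)c1ccccc1
F4 | step 3 | triisopropyl[3-methoxy-5-(methoxymethoxy)-2-methylphenoxy]silane | COCOc1cc(OC)c(C)c(O[Si](C(C)C)(C(C)C)C(C)C)c1
F5 | step 3 | triisopropyl[4-iodo-3-methoxy-5-(methoxymethoxy)-2-methylphenoxy]silane | COCOc1cc(O[Si](C(C)C)(C(C)C)C(C)C)c(C)c(OC)c1I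
F6 | step 7 | 3-methoxy-4-methyl-5-[(triisopropylsilyl)oxy]-2-[(trimethylsilyl)ethynyl]phenol | COc1c(C#C[Si](C)(C)C)c(O)cc(O[Si](C(C)C)(C(C)C)C(C)C)c1C
F7 | step 7 | 4-methoxy-5-methyl-6-[(triisopropylsilyl)oxy]-2-(trimethylsilyl)-1-benzofuran | COc1c(C)c(O[Si](C(C)C)(C(C)C)C(C)C)cc2oc([Si](C)(C)C)cc12
F8 | step 7 | 2-iodo-4-methoxy-5-methyl-6-[(triisopropylsilyl)oxy]-1-benzofuran | COc1c(C)c(O[Si](C(C)C)(C(C)C)C(C)C)cc2oc(I)cc12
F9 | step 7 | [4-methoxy-2,6-bis(methoxymethoxy)phenyl]zinc chloride | Cl[Zn]c1c(OCOC)cc(OC)cc1OCOC
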